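## Structural features

The target is a spiro[5.5]undecane. Ring A (C1–C6) is a cyclohexene-1,3-dione: C1 carries the methoxy group of a vinylogous ester, C2 a methyl group, C3 and C5 are the ketones and C6 is a gem-dimethyl carbon. Ring B (C4, C7–C11) is a cyclohexene with the trisubstituted C8=C9 alkene, the 4-methylpent-3-enyl (homoprenyl) chain on C8 and an isopropyl group on C11; the rings share the all-carbon quaternary C4. There are two adjacent stereocentres, C4 and C11. C4 is stereogenic only because its two carbonyl arms differ at a distance: C3 (enol-ether side) lies cis to the isopropyl group and C5 (gem-dimethyl side) lies trans. The fragile parts are the vinylogous ester (acid, nucleophiles), the two non-enolisable 1,3-dicarbonyl units around C4 and C6 (retro-Claisen opening by alkoxides) and the two trisubstituted alkenes (acid, electrophiles). The real difficulty is threefold: a quaternary spiro centre of defined orientation next to C11; the absolute configuration of C11, which has no heteroatom nearby; and the placement of the side chain, since C8 is 1,4 to C11 but 1,3 to C4, the opposite of what a cycloaddition of a 2-substituted diene with a dienophile activated at C4 prefers. The choice between the C1 and C3 oxygen atoms in the final O-methylation is a further, smaller problem. The key step exploits two features: C11 is beta to the C3 carbonyl, so the C10–C11 bond can be made at the beta carbon of an enone; and the C8=C9 alkene next to the C7 methylene marks ring B as the 1,3-shift isomer of a cyclobutane (C4, C11, C10, C9) that carries a 2-substituted vinyl group on C9.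

## Logic of the disconnections

28 to 27. The O–CH3 bond on the C1 oxygen is cut. The vinylogous ester is the most labile group and is best made last; what remains is a triketone that needs no protection. The forward step must alkylate oxygen and not C2, and the C1 oxygen and not the C3 oxygen.

27 to 25. The C2–C3 bond is cut (Dieckmann). C3 is at the acid oxidation level and C2 is the only enolisable carbon of 25, so the closure has no regiochemical choice. Ring A is opened to a chain on C4 and both stereocentres stay as they are. The base must not open the 1,3-diketone by retro-Claisen attack.

25 to 22. The C6–C1 bond is cut. C6 is the alpha carbon of the C5 ketone and carries the only acidic C–H of 22. A three-carbon acyl unit is removed. The forward step must acylate a fully substituted enolate at carbon and not at oxygen.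

22 to 20. The C4–C5 bond is cut. This is where the spiro configuration is decided: C4 becomes a trigonal ester enolate and the acyl group enters anti to the isopropyl group on C11. The quaternary stereocentre is thereby reduced to 1,2-induction from C11, and any configuration at C4 in 20 is acceptable. The step needs high facial selectivity and C-acylation.

20 to 19. The C4–C7 bond is cut and the C4–C9 bond restored (reverse of a 1,3-shift). The cyclohexene becomes a vinylcyclobutane, which is a [2+2] adduct, and the regiochemistry of ring B becomes a question of where a vinyl group sits on a four-membered ring. The forward shift must beat cycloreversion and leave C11 untouched.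

19 to 14 and 15. The bond between C8 and the side chain is cut. A 2-substituted vinyl group is the carbometalation product of a terminal alkyne, so the side chain comes from a commercial bromide and the alkyne serves as a compact placeholder. The step needs the alkyl group on the internal carbon and tolerance of the ester.

14 to 12. No skeletal bond is cut: the ester C–O bond is exchanged for the C–C bond to the imidazole, and the alkyne C–H for C–Si. The ester is what the later steps need; the acylimidazole is what the photochemical step needs for two-point binding. The exchange must not disturb C11.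

12 to 8 and 11. The C10–C11 and C4–C9 bonds are cut ([2+2]). This gives two small achiral components that hold all carbons of ring B except the side chain, and C11 is left to a catalyst. The forward step must bond C11 to the CH2 terminus, differentiate the faces of the enone and excite only the catalyst-bound enone.

8 to 4 and 5; 4 to 1 and 2. The bond between the carbonyl carbon and the imidazole C2 is cut, then the amide C–N bond. Both are standard acyl substitutions; the only demand is 1,2-addition without over-addition.

11 to 9 and 10. The C(sp)–C(sp2) bond is cut (cross-coupling); the demand is handling of a volatile product.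

## Other disconnections considered

Alternative 1: The cut is the C4–C11 bond. Ring A is traced back to a fully substituted phloroglucinol ether whose ipso carbon C4 carries C7–C10 as a (Z)-alkenyl tether ending in an allylic carbonate, phenol A2. In the forward step zerovalent palladium (Pd2(dba)3 with a chiral diphosphine) ionises the carbonate and the phenoxide attacks the allyl terminus C11 through C4. The arene is dearomatised and ring B closes to spiro dienone A1, which has an isopropenyl group on C11 and keeps the C5 oxygen as a silyl enol ether.
- In its favour: the oxygen pattern of ring A, including the methoxy group on C1, comes from the aromatic starting material, so the regiochemical question in the last step of the chosen plan does not arise. On this point the alternative is the better one. The spiro ring and C11 come from one catalytic asymmetric step, which is equal in kind to the chosen plan. An ionic ring closure is also mechanistically less demanding than a triplet cycloaddition of an acyclic enone.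
- Against it here: an arene cannot carry the gem-dimethyl group, so C6 must be methylated after the key step, which requires unmasking the silyl ether. The resulting anion is delocalised over both oxygen atoms and over C2 and C6. The distinction between C3 and C5, on which the configuration of C4 in A1 rests, then disappears, and the spiro configuration is decided by whether the methyl group enters at C6 or at C2. These positions differ only through the remote C11 substituent.
- Further costs: the isopropenyl group must be hydrogenated beside two trisubstituted alkenes, and A2 needs a stereodefined trisubstituted alkene and a benzylic bond to a crowded arene. A2 is likely to take about as many steps as the chosen route needs to reach 20.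
- Comparison: structurally the chosen plan is stronger, because C4 is fixed by the order in which two different acyl groups are introduced and cannot be lost afterwards.

Alternative 2: The cuts are the C11–isopropyl bond and the C4–C5 bond; ring B is present from the start as the skipped diene ester A4. In the forward step iPrMgBr adds to C11 under copper catalysis (CuBr·SMe2, chiral ferrocenyl diphosphine), and the magnesium enolate is trapped at C4 by 2-methylpropanoyl chloride anti to the new isopropyl group. This gives keto ester A3 in one flask; no ring is formed. A3 is identical with 22, so the endgame is the same as in the chosen plan.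
- In its favour: it would reach 22 in far fewer steps than the eight of the chosen plan (better step economy) and needs no photochemistry. C4 is set by the same anti acylation (equal on that point).
- Against it here: the acceptor is a cyclic enoate with a trisubstituted alkene. This class reacts sluggishly with copper–organomagnesium reagents and lies outside the acyclic, beta-monosubstituted esters for which these ligands are reliable, and a secondary organomagnesium reagent is the least selective nucleophile.
- The C7 methylene of A4 is doubly allylic and gamma to the ester, so deprotonation, migration of the alkene into conjugation and aromatisation compete with addition.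
- A4 has the 1,3 relationship of ester and side chain that a Diels–Alder reaction of a 2-substituted diene with a propiolate does not deliver, so it needs an indirect synthesis.
- Comparison: shorter and operationally simpler, but its stereo-defining step asks a known catalyst system to work on an unfavourable substrate. The chosen plan spends more steps to obtain C11 from a substrate class (chelating 2-acylimidazoles) suited to asymmetric Lewis-acid catalysis.

Alternative 3: The cuts are C4–C7 and C4–C11. Ring A is used intact as cyclic 1,3-dione A6, whose C4 methylene is the nucleophile, and the ring B carbons come from cross-conjugated dienone A7. In the forward step, under a chiral base or amine catalyst, A6 adds through C4 first to the unsubstituted terminus C7 and then intramolecularly (6-endo-trig) to C11, giving spiro triketone A5. The C9 ketone is then removed through the C8 enol triflate and palladium-catalysed reduction, which leaves the C8=C9 alkene.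
- In its favour: it is the most convergent plan and clearly the shortest (better step economy). Ring A arrives complete with methoxy and gem-dimethyl groups, so there is no late regiochemical question (better than the chosen plan). No photochemical or high-temperature step is needed. C11 again rests on one catalytic asymmetric step (equal).
- Against it here: the configuration of C4 relative to C11 depends on which carbonyl group of the planar ring A enolate lies on the side of the isopropyl group in the second Michael addition. C3 and C5 differ only two atoms away from the reacting centre, so little intrinsic preference is expected, and a quaternary centre once formed cannot be corrected.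
- The second addition is to a hindered beta-isopropyl enone and is reversible. Removal of the ketone needs an enolate at C8 that has the stabilised C4 carbanion as a beta leaving group, so retro-Michael opening of ring B threatens, in addition to the choice between C8 and C10.
- Comparison: better in convergence and in the handling of ring A, weaker on the spiro centre, which the chosen plan controls by 1,2-induction from C11 at a centre that can be regenerated as the enolate of 20.

Key step: step 4

Remarks and assumptions on the chemistry:
- The (S,S) ligand is assumed to give the S configuration at C11; the sense of induction is not derived here, and the (R,R) ligand is taken if the first run shows the opposite.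
- 12 is written as the all-trans isomer, in which C11 has the S configuration that the target requires. The adduct has the alkynyl carbon bonded to the acyl-bearing carbon, the orientation usually called head-to-head for enones. Any C9 epimer is carried along, since C9 becomes trigonal in step 7.
- The two precursors are kept as the N-methyl and trimethylsilyl compounds. The changes made are the sensitiser and the placing of the acyl exchange before the organocopper step.

## Route

Step 1
Reactants: 1 (E)-4-methylpent-2-enoic acid; 2 N,O-dimethylhydroxylamine hydrochloride
Product: 4 (E)-N-methoxy-N,4-dimethylpent-2-enamide, via acyl imidazolide 3 (not isolated)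
Conditions: CDI, CH2Cl2, 0 °C to rt; then 2, rt
Reagents that add atoms: none
Why: Amide formation through the acyl imidazolide; the amine hydrochloride is acylated directly while the displaced imidazole takes up HCl, the hindered beta carbon keeps conjugate addition of imidazole slow, and the E alkene is not touched.

Step 2
Reactants: 5 1-methylimidazole; 4 (E)-N-methoxy-N,4-dimethylpent-2-enamide
Product: 8 (E)-4-methyl-1-(1-methylimidazol-2-yl)pent-2-en-1-one, via 2-lithio-1-methylimidazole 6 (not isolated), via lithium tetrahedral adduct 7 (not isolated)
Conditions: n-BuLi, THF, −78 °C; then 4, −78 to 0 °C; aq. NH4Cl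
Reagents that add atoms: none
Why: Lithiation of the imidazole at C2 and acyl substitution on an N-methoxy-N-methylamide; the hard organolithium adds to the carbonyl and not to the beta carbon, the chelated adduct 7 survives until work-up so no second addition occurs, and the E geometry is carried through.

Step 3
Reactants: 9 ethynyl(trimethyl)silane; 10 bromoethene
Product: 11 but-3-en-1-yn-1-yl(trimethyl)silane
Conditions: Pd(PPh3)2Cl2 (2 mol%), copper monoiodide (4 mol%), i-Pr2NH, THF, 0 °C to rt
Reagents that add atoms: none
Why: Sonogashira coupling of a terminal alkyne with a vinyl bromide; the silyl group blocks the second alkyne terminus, and the volatile enyne is distilled or used as a stock solution.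

Step 4
Reactants: 8 (E)-4-methyl-1-(1-methylimidazol-2-yl)pent-2-en-1-one; 11 but-3-en-1-yn-1-yl(trimethyl)silane
Product: 12 (1-methylimidazol-2-yl)[(1S,2S,4S)-2-(propan-2-yl)-4-(trimethylsilylethynyl)cyclobutyl]methanone
Conditions: Sc(OTf)3 (10 mol%), (S,S)-2,6-bis(4-tert-butyl-4,5-dihydrooxazol-2-yl)pyridine (15 mol%), [Ir(dF(CF3)ppy)2(dtbbpy)]PF6 (1 mol%), 11 (5 equiv), i-PrOAc/MeCN 3:1, 450 nm LEDs, Ar, 0 °C
Reagents that add atoms: none
Why: This is an enantioselective crossed [2+2] photocycloaddition under Lewis-acid-controlled triplet sensitisation, the reaction type known for chelating enones (2-acylimidazoles, 2'-hydroxychalcones) with dienes and styrenes. Two-point binding of 8 through N3 and the carbonyl oxygen to the Sc–pybox complex lowers its pi,pi* triplet energy, so that energy transfer from the excited iridium sensitiser is fast to bound 8 and slow to free 8 and to 11; an iridium sensitiser is taken because the triplet energy of Ru(bpy)3(PF6)2 is expected to be too low for a chromophore without an aryl group on the alkene. In the triplet the unstabilised beta carbon C11 attacks the unsubstituted terminus C10 of 11, which gives the more stable of the possible 1,4-diradicals, an alpha-acyl radical at C4 and a propargylic radical at C9. After intersystem crossing these two centres combine to the C4–C9 bond, so the four-membered ring is closed stepwise by radical recombination and not by a concerted cycloaddition. C11 is fixed in the first bond formation by the catalyst, whose ligand blocks one face of the chelated s-cis enone. C4 (trans to isopropyl) and C9 (trans to the acyl group) are set at ring closure by steric preference and are temporary, since C9 becomes trigonal in step 7 and C4 in step 8. The step needs regioselectivity (C11 to C10), which the stability of the propargylic and alpha-acyl diradical secures, chemoselectivity for the alkene over the alkyne, which the silyl cap and the unhindered CH2 terminus secure, and excitation of bound 8 only, which the choice of sensitiser secures. Because the triplet of an acyclic enone decays quickly by twisting, 11 is used in fivefold excess, and both alkene isomers of 8 react through the same triplet.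

Step 5
Reactants: 12 (1-methylimidazol-2-yl)[(1S,2S,4S)-2-(propan-2-yl)-4-(trimethylsilylethynyl)cyclobutyl]methanone
Product: 14 methyl (1S,2S,4S)-2-ethynyl-4-(propan-2-yl)cyclobutane-1-carboxylate, via acylimidazolium triflate 13 (not isolated)
Conditions: MeOTf, 4 Å MS, MeCN, rt; then MeOH, K2CO3 (0.3 equiv), 0 °C to rt
Reagents that add atoms: methanol, CO
Why: N-Methylation turns the imidazole into an azolium leaving group (the usual unmasking of a 2-acylimidazole); methoxide then gives the methyl ester by acyl substitution and in the same operation cleaves the C(sp)–Si bond. C11 is not acidic and keeps its configuration, and C4 can epimerise only towards the all-trans arrangement it already has. The exchange is placed here because an ester, unlike the chelating and more acidic ketone, is inert to the organocopper reagent of step 6.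

Step 6
Reactants: 15 5-bromo-2-methylpent-2-ene; 14 methyl (1S,2S,4S)-2-ethynyl-4-(propan-2-yl)cyclobutane-1-carboxylate
Product: 19 methyl (1S,2S,4S)-2-(6-methylhepta-1,5-dien-2-yl)-4-(propan-2-yl)cyclobutane-1-carboxylate, via homoprenylmagnesium bromide 16 (not isolated), via homoprenylcopper 17 (not isolated), via alkenylcopper adduct 18 (not isolated)
Conditions: 15, Mg, Et2O, rt; CuBr·SMe2 (1 equiv), Et2O/Me2S, −45 °C; then 14, −30 to −20 °C; aq. NH4Cl
Reagents that add atoms: none
Why: Carbocupration of a terminal alkyne: the alkylcopper–magnesium bromide reagent adds syn across the triple bond with the alkyl group on the internal carbon C8 and copper on the terminal carbon C7, and protonolysis of 18 leaves the 1,1-disubstituted alkene. At −25 °C the reagent neither adds to the ester nor deprotonates it, and no stereocentre is involved.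

Step 7
Reactants: 19 methyl (1S,2S,4S)-2-(6-methylhepta-1,5-dien-2-yl)-4-(propan-2-yl)cyclobutane-1-carboxylate
Product: 20 methyl (1R,6S)-3-(4-methylpent-3-en-1-yl)-6-(propan-2-yl)cyclohex-3-ene-1-carboxylate
Conditions: 1,2-dichlorobenzene (0.02 M), BHT (5 mol%), sealed tube, 200 °C
Reagents that add atoms: none
Why: Thermal vinylcyclobutane-to-cyclohexene rearrangement (formal 1,3-shift): the C4–C9 bond, weakened by ring strain, the ester on C4 and the vinyl group on C9, breaks to an alpha-ester radical and a 2-alkylallyl radical, which recombine at C7 to the six-membered ring. The substituent on C8 removes the conformational preference that would hold C7 away from C4; C11 is never a radical centre and keeps its S configuration. The C1 epimer of 20 that forms alongside converges with it in step 8.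

Step 8
Reactants: 20 methyl (1R,6S)-3-(4-methylpent-3-en-1-yl)-6-(propan-2-yl)cyclohex-3-ene-1-carboxylate
Product: 22 methyl (1S,6S)-1-(2-methylpropanoyl)-3-(4-methylpent-3-en-1-yl)-6-(propan-2-yl)cyclohex-3-ene-1-carboxylate, via lithium ester enolate 21 (not isolated)
Conditions: LDA, THF, −78 °C; then i-PrCOCl, −78 to −40 °C
Reagents that add atoms: 2-methylpropanoyl chloride, CC(C)C(Cl)=O
Why: C-Acylation of a lithium ester enolate with an acid chloride. The enolate is planar at C4; the isopropyl group on C11 takes the pseudoaxial position to avoid allylic strain with the exocyclic enolate and shields one face, so the acyl group enters anti to it. C5 therefore ends trans and the ester carbon C3 cis to isopropyl, which is the spiro configuration of the target (1,2-induction from C11).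

Step 9
Reactants: 22 methyl (1S,6S)-1-(2-methylpropanoyl)-3-(4-methylpent-3-en-1-yl)-6-(propan-2-yl)cyclohex-3-ene-1-carboxylate
Product: 25 methyl (1S,6S)-1-(2,2-dimethyl-3-oxopentanoyl)-3-(4-methylpent-3-en-1-yl)-6-(propan-2-yl)cyclohex-3-ene-1-carboxylate, via lithium ketone enolate 23 (not isolated), via bromomagnesium enolate 24 (not isolated)
Conditions: LDA, THF, −78 to −30 °C; MgBr2·OEt2, −78 °C; then EtCOCl, −78 to 0 °C
Reagents that add atoms: propanoyl chloride, CCC(Cl)=O
Why: C-Acylation of a ketone enolate: the isopropyl methine C6–H is the only acidic C–H of 22, the magnesium enolate favours bond formation at carbon over oxygen, and the product has no proton between its two ketones, so it cannot quench unreacted enolate. No stereocentre is affected.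

Step 10
Reactants: 25 methyl (1S,6S)-1-(2,2-dimethyl-3-oxopentanoyl)-3-(4-methylpent-3-en-1-yl)-6-(propan-2-yl)cyclohex-3-ene-1-carboxylate
Product: 27 (6R,11S)-3-hydroxy-2,4,4-trimethyl-8-(4-methylpent-3-en-1-yl)-11-(propan-2-yl)spiro[5.5]undeca-2,8-diene-1,5-dione, via lithium enolate of the spiro triketone 26 (not isolated)
Conditions: LiHMDS (2.2 equiv), THF, −78 to 0 °C; then 1 M HCl
Reagents that add atoms: none
Why: Dieckmann condensation: the only enolisable position of 25 is the C2 methylene, whose enolate attacks the C3 ester (6-exo-trig) and closes ring A. The triketone is at once converted into its stabilised enolate 26, which drives the closure and shields C1 and C3 from the lithium methoxide released, while the low temperature and the non-nucleophilic base keep retro-Claisen opening at C5 slow. C4 and C11 are untouched.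

Step 11
Reactants: 27 (6R,11S)-3-hydroxy-2,4,4-trimethyl-8-(4-methylpent-3-en-1-yl)-11-(propan-2-yl)spiro[5.5]undeca-2,8-diene-1,5-dione
Product: 28 (6R,11S)-3-methoxy-2,4,4-trimethyl-8-(4-methylpent-3-en-1-yl)-11-(propan-2-yl)spiro[5.5]undeca-2,8-diene-1,5-dione
Conditions: Me3SiCHN2, MeOH/PhMe 1:4, 0 °C to rt
Reagents that add atoms: (trimethylsilyl)diazomethane, C[Si](C)(C)C=[N+]=[N-]
Why: O-Methylation of a vinylogous acid with a diazoalkane: 27 protonates the reagent, methanol removes silicon, and the methyldiazonium ion alkylates the enolate at oxygen. The oxygen on C3 lies next to the spiro centre and on the side of the isopropyl-bearing C11, whereas the oxygen on C1 lies between a methyl group and the gem-dimethyl carbon, so the less shielded C1 oxygen should react. No stereocentre is touched.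

## Compound list

1 | (E)-4-methylpent-2-enoic acid | CC(C)/C=C/C(O)=O | starting material
2 | N,O-dimethylhydroxylamine hydrochloride | CNOC.Cl | starting material
3 | (E)-1-(imidazol-1-yl)-4-methylpent-2-en-1-one (acyl imidazolide; not isolated) | CC(C)/C=C/C(=O)n1ccnc1 | intermediate
4 | (E)-N-methoxy-N,4-dimethylpent-2-enamide | CC(C)/C=C/C(=O)N(C)OC | intermediate
5 | 1-methylimidazole | Cn1ccnc1 | starting material
6 | 2-lithio-1-methylimidazole (not isolated) | [Li]c1nccn1C | intermediate
7 | lithium (E)-1-[methoxy(methyl)amino]-4-methyl-1-(1-methylimidazol-2-yl)pent-2-en-1-olate (tetrahedral adduct; not isolated) | CC(C)/C=C/C(O[Li])(N(C)OC)c1nccn1C | intermediate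
8 | (E)-4-methyl-1-(1-methylimidazol-2-yl)pent-2-en-1-one | CC(C)/C=C/C(=O)c1nccn1C | intermediate
9 | ethynyl(trimethyl)silane | C#C[Si](C)(C)C | starting material
10 | bromoethene | C=CBr | starting material
11 | but-3-en-1-yn-1-yl(trimethyl)silane | C=CC#C[Si](C)(C)C | intermediate
12 | (1-methylimidazol-2-yl)[(1S,2S,4S)-2-(propan-2-yl)-4-(trimethylsilylethynyl)cyclobutyl]methanone (all-trans) | CC(C)[C@@H]1C[C@H](C#C[Si](C)(C)C)[C@H]1C(=O)c1nccn1C | intermediate
13 | 1,3-dimethyl-2-[(1S,2S,4S)-2-(propan-2-yl)-4-(trimethylsilylethynyl)cyclobutanecarbonyl]imidazolium triflate (not isolated) | CC(C)[C@@H]1C[C@H](C#C[Si](C)(C)C)[C@H]1C(=O)c1n(C)cc[n+]1C.[O-]S(=O)(=O)C(F)(F)F | intermediate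
14 | methyl (1S,2S,4S)-2-ethynyl-4-(propan-2-yl)cyclobutane-1-carboxylate | CC(C)[C@@H]1C[C@H](C#C)[C@H]1C(=O)OC | intermediate
15 | 5-bromo-2-methylpent-2-ene | CC(C)=CCCBr | starting material
16 | (4-methylpent-3-en-1-yl)magnesium bromide (not isolated) | CC(C)=CCC[Mg]Br | intermediate
17 | (4-methylpent-3-en-1-yl)copper, as its MgBr2 complex (not isolated) | CC(C)=CCC[Cu] | intermediate
18 | [(E)-2-[(1S,2S,3S)-2-(methoxycarbonyl)-3-(propan-2-yl)cyclobutyl]-6-methylhepta-1,5-dien-1-yl]copper (not isolated) | CC(C)[C@@H]1C[C@H](/C(CCC=C(C)C)=C/[Cu])[C@H]1C(=O)OC | intermediate
19 | methyl (1S,2S,4S)-2-(6-methylhepta-1,5-dien-2-yl)-4-(propan-2-yl)cyclobutane-1-carboxylate | CC(C)[C@@H]1C[C@H](C(=C)CCC=C(C)C)[C@H]1C(=O)OC | intermediate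
20 | methyl (1R,6S)-3-(4-methylpent-3-en-1-yl)-6-(propan-2-yl)cyclohex-3-ene-1-carboxylate (trans isomer drawn; the C1 epimer accompanies it and converges in step 8) | COC(=O)[C@@H]1CC(CCC=C(C)C)=CC[C@H]1C(C)C | intermediate
21 | lithium methoxy[(6S)-3-(4-methylpent-3-en-1-yl)-6-(propan-2-yl)cyclohex-3-en-1-ylidene]methanolate (ester enolate; not isolated) | COC(O[Li])=C1CC(CCC=C(C)C)=CC[C@H]1C(C)C | intermediate
22 | methyl (1S,6S)-1-(2-methylpropanoyl)-3-(4-methylpent-3-en-1-yl)-6-(propan-2-yl)cyclohex-3-ene-1-carboxylate (ester cis to isopropyl) | COC(=O)[C@]1(CC(CCC=C(C)C)=CC[C@H]1C(C)C)C(=O)C(C)C | intermediate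
23 | lithium enolate of 22 at C6 (not isolated) | COC(=O)[C@]1(CC(CCC=C(C)C)=CC[C@H]1C(C)C)C(O[Li])=C(C)C | intermediate
24 | bromomagnesium enolate of 22 at C6 (not isolated) | COC(=O)[C@]1(CC(CCC=C(C)C)=CC[C@H]1C(C)C)C(O[Mg]Br)=C(C)C | intermediate
25 | methyl (1S,6S)-1-(2,2-dimethyl-3-oxopentanoyl)-3-(4-methylpent-3-en-1-yl)-6-(propan-2-yl)cyclohex-3-ene-1-carboxylate | COC(=O)[C@]1(CC(CCC=C(C)C)=CC[C@H]1C(C)C)C(=O)C(C)(C)C(=O)CC | intermediate
26 | lithium (6R,11S)-2,4,4-trimethyl-8-(4-methylpent-3-en-1-yl)-1,5-dioxo-11-(propan-2-yl)spiro[5.5]undeca-2,8-dien-3-olate (not isolated) | [Li]OC1=C(C)C(=O)[C@]2(CC(CCC=C(C)C)=CC[C@H]2C(C)C)C(=O)C1(C)C | intermediate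
27 | (6R,11S)-3-hydroxy-2,4,4-trimethyl-8-(4-methylpent-3-en-1-yl)-11-(propan-2-yl)spiro[5.5]undeca-2,8-diene-1,5-dione (enol form of the 1,3,5-trione) | OC1=C(C)C(=O)[C@]2(CC(CCC=C(C)C)=CC[C@H]2C(C)C)C(=O)C1(C)C | intermediate
28 | (6R,11S)-3-methoxy-2,4,4-trimethyl-8-(4-methylpent-3-en-1-yl)-11-(propan-2-yl)spiro[5.5]undeca-2,8-diene-1,5-dione | COC1=C(C)C(=O)[C@]2(CC(CCC=C(C)C)=CC[C@H]2C(C)C)C(=O)C1(C)C | target

## Step count and least certain steps

Total: 11 steps. Longest linear sequence: 10 steps (steps 1, 2, 4, 5, 6, 7, 8, 9, 10 and 11, from 1 to 28); step 3 is the only side branch.

Step 4 (key step). Most likely to go wrong: the triplet of an acyclic beta-alkyl enone relaxes by twisting about the alkene (E/Z isomerisation, hydrogen transfer from the isopropyl methine with deconjugation) faster than 11 captures it. Energy transfer to unbound 8 also opens a racemic channel, so either conversion or enantiomeric purity suffers. A smaller risk is first bond formation at C4 instead of C11. Fallback, from 8 and 11, returning at 14: the cycloaddition is run for conversion only, with Sc(OTf)3 but no chiral ligand and thioxanthone as sensitiser (405 nm), to give the racemic all-trans cycloadduct F1. N-Methylation as in step 5 gives the racemic acylimidazolium triflate F2, which is intercepted with the lithium salt of (S)-4-benzyloxazolidin-2-one. Of the two diastereomeric imides, the one with the (1S,2S,4S) acyl group, imide F3, is separated by chromatography or crystallisation. It is cleaved (MeOMgBr, MeOH, 0 °C; then K2CO3, MeOH) to 14 with return of the auxiliary. Catalyst control is thus replaced by a covalent resolving group. If the cycloaddition cannot be made preparatively useful at all, the Diels–Alder entry under step 7 supplies 20 without photochemistry.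

Step 7. Most likely to go wrong: cleavage of the 1,4-diradical across C10–C11 (cycloreversion to an enoate and a triene) competing with recombination at C7, since both paths start from the same intermediate and fragmentation gains entropy at 200 °C. Fallback: it does not set out from a numbered compound. It starts from the commercial compounds myrcene F4 and methyl (E)-4-oxopent-2-enoate F5, replaces steps 1 to 7 and returns at 20. A catalytic enantioselective Diels–Alder reaction is run with a chiral oxazaborolidinium Lewis acid (from the diphenylprolinol-derived B-o-tolyl oxazaborolidine and HNTf2; enantiomer chosen for the required sense; CH2Cl2, −78 °C). The ketone is the stronger activating group and the site of Lewis-acid binding, so it places the substituted diene carbon para to the carbon that bears it. The product is the trans keto ester F6, with the side chain on C8 and the acetyl group on C11. Wittig methylenation (Ph3P=CH2, THF, −78 to 0 °C) gives isopropenyl ester F7. Hydrogenation of the 1,1-disubstituted alkene only (RhCl(PPh3)3, H2, benzene) gives 20 as its trans isomer. The regiochemistry of ring B is then set by the substituents of the dienophile and not by a rearrangement.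

Step 6. Most likely to go wrong: slow or incomplete addition to an alkyne that is branched at the propargylic carbon, while the alkylcopper reagent decomposes above about −10 °C, so that 14 is recovered. Fallback, from 14, returning at 19: Markovnikov hydroiodination (Me3SiCl, sodium iodide, H2O, MeCN) gives the 2-iodoalkene F8. Negishi coupling with (4-methylpent-3-en-1-yl)zinc bromide F9 (from 15, Zn, LiCl, THF) under Pd(dppf)Cl2 catalysis then gives 19. The bond to C8 is made by cross-coupling instead of by addition across the triple bond.

Step 9. Most likely to go wrong: acylation at oxygen instead of carbon, because C6 is fully substituted and flanked by the quaternary C4. Fallback, from 22 (through its enolate 23), returning at 25: aldol addition to propanal at −78 °C gives the beta-hydroxy ketone F10 (carbinol epimers, of no consequence). Oxidation with the periodinane DMP (CH2Cl2, rt) gives 25. An aldehyde cannot react productively at oxygen, and the cyclic transition state of the aldol addition copes better with the crowded carbon.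

Step 11. Most likely to go wrong: methylation at the C3 oxygen, and to a lesser degree at C2, since the two oxygen atoms of the enolised 1,3-diketone differ only in their surroundings. Fallback, from 27 to 28 without a new compound: acid-catalysed exchange with methanol (MeOH, HC(OMe)3, camphorsulfonic acid, rt). This forms the enol ether reversibly through the hemiketal, so the outcome is under thermodynamic control and the crowding next to the spiro centre disfavours the C3 ether. Material methylated at the wrong oxygen is hydrolysed back to 27 (aq. HCl, THF) and resubmitted.

## Further compounds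

F1 | step 4 | racemic (1-methylimidazol-2-yl)[(1S*,2S*,4S*)-2-(propan-2-yl)-4-(trimethylsilylethynyl)cyclobutyl]methanone | CC(C)[C@@H]1C[C@H](C#C[Si](C)(C)C)[C@H]1C(=O)c1nccn1C.CC(C)[C@H]1C[C@@H](C#C[Si](C)(C)C)[C@@H]1C(=O)c1nccn1C
F2 | step 4 | racemic 1,3-dimethyl-2-[(1S*,2S*,4S*)-2-(propan-2-yl)-4-(trimethylsilylethynyl)cyclobutanecarbonyl]imidazolium triflate | CC(C)[C@@H]1C[C@H](C#C[Si](C)(C)C)[C@H]1C(=O)c1n(C)cc[n+]1C.CC(C)[C@H]1C[C@@H](C#C[Si](C)(C)C)[C@@H]1C(=O)c1n(C)cc[n+]1C.[O-]S(=O)(=O)C(F)(F)F.[O-]S(=O)(=O)C(F)(F)F
F3 | step 4 | (4S)-4-benzyl-3-[(1S,2S,4S)-2-(propan-2-yl)-4-(trimethylsilylethynyl)cyclobutanecarbonyl]oxazolidin-2-one | CC(C)[C@@H]1C[C@H](C#C[Si](C)(C)C)[C@H]1C(=O)N1[C@@H](Cc2ccccc2)COC1=O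
F4 | step 7 | myrcene (7-methyl-3-methylideneocta-1,6-diene) | C=CC(=C)CCC=C(C)C
F5 | step 7 | methyl (E)-4-oxopent-2-enoate | COC(=O)/C=C/C(C)=O
F6 | step 7 | methyl (1R,6R)-6-acetyl-3-(4-methylpent-3-en-1-yl)cyclohex-3-ene-1-carboxylate | COC(=O)[C@@H]1CC(CCC=C(C)C)=CC[C@H]1C(C)=O
F7 | step 7 | methyl (1R,6R)-3-(4-methylpent-3-en-1-yl)-6-(prop-1-en-2-yl)cyclohex-3-ene-1-carboxylate | COC(=O)[C@@H]1CC(CCC=C(C)C)=CC[C@H]1C(C)=C
F8 | step 6 | methyl (1S,2S,4S)-2-(1-iodoethenyl)-4-(propan-2-yl)cyclobutane-1-carboxylate | CC(C)[C@@H]1C[C@H](C(I)=C)[C@H]1C(=O)OC
F9 | step 6 | (4-methylpent-3-en-1-yl)zinc bromide | CC(C)=CCC[Zn]Br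
F10 | step 9 | methyl (1S,6S)-1-(3-hydroxy-2,2-dimethylpentanoyl)-3-(4-methylpent-3-en-1-yl)-6-(propan-2-yl)cyclohex-3-ene-1-carboxylate | COC(=O)[C@]1(CC(CCC=C(C)C)=CC[C@H]1C(C)C)C(=O)C(C)(C)C(O)CC
F0 | step 11 | none | none
A1 | alternative 1 | (6S,11S)-5-(tert-butyldimethylsilyloxy)-3-methoxy-2,4-dimethyl-8-(4-methylpent-3-en-1-yl)-11-(prop-1-en-2-yl)spiro[5.5]undeca-2,4,8-trien-1-one | COC1=C(C)C(=O)[C@]2(CC(CCC=C(C)C)=CC[C@H]2C(C)=C)C(O[Si](C)(C)C(C)(C)C)=C1C
A2 | alternative 1 | (2E,5Z)-6-{[2-(tert-butyldimethylsilyloxy)-6-hydroxy-4-methoxy-3,5-dimethylphenyl]methyl}-2,10-dimethylundeca-2,5,9-trien-1-yl methyl carbonate | COC(=O)OC/C(C)=C/C/C=C(/CCC=C(C)C)Cc1c(O)c(C)c(OC)c(C)c1O[Si](C)(C)C(C)(C)C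
A3 | alternative 2 | methyl (1S,6S)-1-(2-methylpropanoyl)-3-(4-methylpent-3-en-1-yl)-6-(propan-2-yl)cyclohex-3-ene-1-carboxylate (identical with 22) | COC(=O)[C@]1(CC(CCC=C(C)C)=CC[C@H]1C(C)C)C(=O)C(C)C
A4 | alternative 2 | methyl 5-(4-methylpent-3-en-1-yl)cyclohexa-1,4-diene-1-carboxylate | COC(=O)C1=CCC=C(CCC=C(C)C)C1
A5 | alternative 3 | 3-methoxy-2,4,4-trimethyl-8-(4-methylpent-3-en-1-yl)-11-(propan-2-yl)spiro[5.5]undec-2-ene-1,5,9-trione, configured as in the SMILES | COC1=C(C)C(=O)[C@]2(C[C@H](CCC=C(C)C)C(=O)C[C@H]2C(C)C)C(=O)C1(C)C
A6 | alternative 3 | 5-methoxy-4,6,6-trimethylcyclohex-4-ene-1,3-dione | COC1=C(C)C(=O)CC(=O)C1(C)C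
A7 | alternative 3 | (E)-6-methyl-2-(4-methylpent-3-en-1-yl)hepta-1,4-dien-3-one | C=C(CCC=C(C)C)C(=O)/C=C/C(C)C
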